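**Plan**

- Retrosynthesis: the three O–S bonds of the sulfate esters are cut first (back to geraldol), then the two benzyl O–C bonds, then C4–C4a and O1–C2 of ring C (back to resorcinol and an α-benzyloxy aroylacetate), and last the aroyl–Cα bond (the later C2–C3).
- Forward: ring B comes in with purchased O-benzylvanillic acid, the C2–C3 bond is made by enolate acylation, and ring C is closed onto ready-made ring A (resorcinol) in one thermal step. Hydrogenolysis, trisulfation and proton exchange follow.
- Enabling feature: in ring A, C4a sits ortho to O1 and para to the O7 hydroxyl, so it is simply C4 of unprotected resorcinol. Free resorcinol can therefore take the acyl carbon at that position and supply the neighbouring hydroxyl as O1.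
- Stereochemistry: the target has no stereocentre. The one stereocentre on the way (Cα of the keto ester) is racemic and becomes sp2 when ring C aromatises.

Key step: step 3

Remark on the chemistry: the target is taken as the free tris(hydrogen sulfate) exactly as drawn. Because aryl hydrogen sulfates hydrolyse under their own acidity, the stable tripotassium salt is made first and the acid is released from it in the cold in the last step.

**Route**

Step 1
Reactants: 1 4-(benzyloxy)-3-methoxybenzoic acid (O-benzylvanillic acid, purchased)
Product: 2 4-(benzyloxy)-3-methoxybenzoyl chloride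
Conditions: (COCl)2 (1.3 equiv), DMF (cat.), CH2Cl2, 0 °C → rt; evaporated and used crude
Reagents that add atoms: oxalyl chloride, O=C(Cl)C(=O)Cl
Why: DMF-catalysed acid chloride formation (Vilsmeier-type activation) is mild enough to leave the benzyl and methyl aryl ethers untouched, and all by-products are gases.

Step 2
Reactants: 2 4-(benzyloxy)-3-methoxybenzoyl chloride; 3 ethyl 2-(benzyloxy)acetate
Product: 5 ethyl 2-(benzyloxy)-3-[4-(benzyloxy)-3-methoxyphenyl]-3-oxopropanoate (racemic), via lithium enolate 4 (not isolated)
Conditions: 3 (2.0 equiv), LiN(SiMe3)2 (2.0 equiv), THF, −78 °C; then 2, −78 → −20 °C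
Reagents that add atoms: none
Why: This is a crossed Claisen-type C-acylation of a chelated lithium α-alkoxy ester enolate by an acid chloride at low temperature, where the second equivalent of enolate takes up the proton of the more acidic β-keto ester and so prevents double acylation.

Step 3
Reactants: 5 ethyl 2-(benzyloxy)-3-[4-(benzyloxy)-3-methoxyphenyl]-3-oxopropanoate; 6 resorcinol
Product: 9 3,4'-di-O-benzylgeraldol (3-(benzyloxy)-2-[4-(benzyloxy)-3-methoxyphenyl]-7-hydroxy-4H-chromen-4-one), via α-oxoketene 7 (not isolated), via aryl diketone 8 (not isolated)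
Conditions: 6 (3 equiv), neat melt, no catalyst, Ar stream, 230 °C (EtOH and H2O distilled out)
Reagents that add atoms: none
Why: On heating, 5 should lose ethanol to give the α-oxoketene 7, which resorcinol captures either at oxygen, followed by a thermal acyl shift to the ring, or directly at its C4, so that the aryl diketone 8 with the new C4–C4a bond results. The hydroxyl ortho to the new ketone then adds to the aroyl carbonyl in a 6-exo-trig closure (O1–C2), and loss of water aromatises ring C. The closest known reaction type is the Mentzer pyrone synthesis, the catalyst-free thermal condensation of phenols with β-keto esters (α-substituted ones included) to chromones and flavones. No stereocentre is formed, and the racemic α-carbon of 5 becomes the sp2 carbon C3. The step needs acylation at resorcinol C4 and not C2, which the crowding of C2 between two hydroxyls and the ortho/para activation of C4 should secure, and it needs chromone instead of coumarin, which the absence of acid (no activation of the aroyl ketone for a Pechmann-type ring attack), the electron-rich and therefore weakly electrophilic aroyl group and the α-benzyloxy substituent should secure. The excess of resorcinol should keep the free 7-hydroxyl of 9 from being acylated by a second ketene.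

Step 4
Reactants: 9 3,4'-di-O-benzylgeraldol
Product: 10 geraldol (3,7-dihydroxy-2-(4-hydroxy-3-methoxyphenyl)-4H-chromen-4-one)
Conditions: H2 (1 atm), 10% Pd/C, THF/MeOH, rt
Reagents that add atoms: none
Why: Catalytic hydrogenolysis should cleave both benzyl ethers, while the tetrasubstituted, vinylogous-ester C2–C3 double bond of the flavonol resists hydrogenation at atmospheric pressure and room temperature.

Step 5
Reactants: 10 geraldol
Product: 12 tripotassium geraldol 3,7,4'-trisulfate, via tris(pyridinium) trisulfate 11 (not isolated)
Conditions: SO3·pyridine (15 equiv), pyridine, 65 °C; then KOH, MeOH/H2O, 0 °C, pH 8; Sephadex G-10, H2O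
Reagents that add atoms: sulfur trioxide–pyridine complex, O=S(=O)([O-])[n+]1ccccc1; potassium hydroxide, [K+].[OH-]
Why: O-Sulfonation of phenols with an SO3–amine complex is standard, the large excess and warming should also drive the less nucleophilic, hydrogen-bonded 3-hydroxyl to completion (there is no 5-hydroxyl to leave behind), and potassium exchange gives a stable salt that size exclusion frees from inorganic sulfate.

Step 6
Reactants: 12 tripotassium geraldol 3,7,4'-trisulfate
Product: 13 geraldol 3,7,4'-tris(hydrogen sulfate), the target
Conditions: Dowex 50W-X8 (H+ form), H2O, 0–4 °C; eluate freeze-dried at once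
Reagents that add atoms: none
Why: Cation exchange on a strongly acidic sulfonic resin replaces potassium by protons, and the low temperature, short contact time and immediate freeze-drying should hold back acid-catalysed S–O hydrolysis.

**Compound list**

1 | 4-(benzyloxy)-3-methoxybenzoic acid | COc1cc(C(=O)O)ccc1OCc1ccccc1 | starting material
2 | 4-(benzyloxy)-3-methoxybenzoyl chloride | COc1cc(C(=O)Cl)ccc1OCc1ccccc1 | intermediate
3 | ethyl 2-(benzyloxy)acetate | CCOC(=O)COCc1ccccc1 | starting material
4 | lithium enolate of ethyl 2-(benzyloxy)acetate (formed in the flask, enolate geometry left open) | CCOC([O-])=COCc1ccccc1.[Li+] | intermediate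
5 | ethyl 2-(benzyloxy)-3-[4-(benzyloxy)-3-methoxyphenyl]-3-oxopropanoate (racemic) | CCOC(=O)C(OCc1ccccc1)C(=O)c1ccc(OCc2ccccc2)c(OC)c1 | intermediate
6 | resorcinol | Oc1cccc(O)c1 | starting material
7 | 2-(benzyloxy)-3-[4-(benzyloxy)-3-methoxyphenyl]-3-oxoprop-1-en-1-one (α-oxoketene, formed in the flask) | O=C=C(OCc1ccccc1)C(=O)c1ccc(OCc2ccccc2)c(OC)c1 | intermediate
8 | 2-(benzyloxy)-1-[4-(benzyloxy)-3-methoxyphenyl]-3-(2,4-dihydroxyphenyl)propane-1,3-dione (racemic, formed in the flask) | O=C(c1ccc(O)cc1O)C(OCc1ccccc1)C(=O)c1ccc(OCc2ccccc2)c(OC)c1 | intermediate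
9 | 3,4'-di-O-benzylgeraldol, 3-(benzyloxy)-2-[4-(benzyloxy)-3-methoxyphenyl]-7-hydroxy-4H-chromen-4-one | COc1cc(-c2oc3cc(O)ccc3c(=O)c2OCc2ccccc2)ccc1OCc1ccccc1 | intermediate
10 | geraldol, 3,7-dihydroxy-2-(4-hydroxy-3-methoxyphenyl)-4H-chromen-4-one | COc1cc(-c2oc3cc(O)ccc3c(=O)c2O)ccc1O | intermediate
11 | tris(pyridinium) geraldol 3,7,4'-trisulfate (formed in the flask) | COc1cc(-c2oc3cc(OS(=O)(=O)[O-])ccc3c(=O)c2OS(=O)(=O)[O-])ccc1OS(=O)(=O)[O-].c1cc[nH+]cc1.c1cc[nH+]cc1.c1cc[nH+]cc1 | intermediate
12 | tripotassium geraldol 3,7,4'-trisulfate | COc1cc(-c2oc3cc(OS(=O)(=O)[O-])ccc3c(=O)c2OS(=O)(=O)[O-])ccc1OS(=O)(=O)[O-].[K+].[K+].[K+] | intermediate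
13 | geraldol 3,7,4'-tris(hydrogen sulfate) (CNP0382475.0) | COc1cc(-c2oc3cc(OS(=O)(=O)O)ccc3c(=O)c2OS(=O)(=O)O)ccc1OS(=O)(=O)O | target

**Count**

Total steps: 6. Longest linear sequence: 6 steps (1 → 2 → 5 → 9 → 10 → 12 → 13); 3 and 6 are purchased partners.

**Steps most likely to fail**

1. Step 3. The melt may divert the ketene into O-acyl products that do not rearrange, into attack at resorcinol C2 or into Pechmann-type closure, or the benzyl ethers may be shed at the temperature needed, so that little flavone forms. The fallback sets out from resorcinol 6 and comes back at geraldol 10. Resorcinol is C-acetylated with acetic acid and ZnCl2 at 140 °C (Nencki reaction) to 2,4-dihydroxyacetophenone F1. The para hydroxyl alone is benzylated (benzyl bromide, K2CO3, acetone, reflux; the ortho hydroxyl is held back by its hydrogen bond to the ketone) to give 1-[4-(benzyloxy)-2-hydroxyphenyl]ethan-1-one F2. Claisen–Schmidt condensation with purchased 4-(benzyloxy)-3-methoxybenzaldehyde (KOH, EtOH, rt) should give (E)-1-[4-(benzyloxy)-2-hydroxyphenyl]-3-[4-(benzyloxy)-3-methoxyphenyl]prop-2-en-1-one F3. Algar–Flynn–Oyamada oxidation (H2O2, NaOH, MeOH, 0 °C → rt) then closes ring C and installs the 3-hydroxyl, giving 7,4'-di-O-benzylgeraldol F4. Hydrogenolysis under the conditions of step 4 returns to 10.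

2. Step 5. Sulfation may stop short at the hydrogen-bonded 3-hydroxyl, or that sulfate may be lost during the basic work-up, leaving mixtures of partially sulfated salts that are hard to separate. The fallback sets out from geraldol 10 and comes back at the tripotassium salt 12. Geraldol is treated with 2,2,2-trichloroethyl chlorosulfate (Et3N, DMAP, THF, 0 °C → rt) to give geraldol 3,7,4'-tris(2,2,2-trichloroethyl sulfate) F5, a neutral compound that can be purified on silica and checked for complete sulfation. Reductive removal of the three trichloroethyl groups with Zn dust and HCOONH4 in MeOH should give triammonium geraldol 3,7,4'-trisulfate F6. KOH (3 equiv) in MeOH, with evaporation of the ammonia, then gives 12.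

3. Step 6. One or more sulfate esters may be hydrolysed under acid catalysis on the resin bed or while the acidic eluate is concentrated. The fallback sets out from geraldol 10 and comes back at the target 13. Geraldol is sulfated with SO3·pyridine as in step 5, but the mixture is quenched with aqueous Ba(OH)2. This removes the excess sulfate as BaSO4, and after evaporation of pyridine leaves the water-soluble barium geraldol 3,7,4'-trisulfate F7 (three barium ions per two trianions). Addition of exactly the equivalent amount of dilute H2SO4 at 0 °C precipitates BaSO4. The filtrate, which is never more acidic than the product itself and never touches a resin, is freeze-dried to 13.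

**Further compounds**

F1 | step 3 | 2,4-dihydroxyacetophenone | CC(=O)c1ccc(O)cc1O
F2 | step 3 | 1-[4-(benzyloxy)-2-hydroxyphenyl]ethan-1-one | CC(=O)c1ccc(OCc2ccccc2)cc1O
F3 | step 3 | (E)-1-[4-(benzyloxy)-2-hydroxyphenyl]-3-[4-(benzyloxy)-3-methoxyphenyl]prop-2-en-1-one | COc1cc(/C=C/C(=O)c2ccc(OCc3ccccc3)cc2O)ccc1OCc1ccccc1
F4 | step 3 | 7,4'-di-O-benzylgeraldol, 7-(benzyloxy)-2-[4-(benzyloxy)-3-methoxyphenyl]-3-hydroxy-4H-chromen-4-one | COc1cc(-c2oc3cc(OCc4ccccc4)ccc3c(=O)c2O)ccc1OCc1ccccc1
F5 | step 5 | geraldol 3,7,4'-tris(2,2,2-trichloroethyl sulfate) | COc1cc(-c2oc3cc(OS(=O)(=O)OCC(Cl)(Cl)Cl)ccc3c(=O)c2OS(=O)(=O)OCC(Cl)(Cl)Cl)ccc1OS(=O)(=O)OCC(Cl)(Cl)Cl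
F6 | step 5 | triammonium geraldol 3,7,4'-trisulfate | COc1cc(-c2oc3cc(OS(=O)(=O)[O-])ccc3c(=O)c2OS(=O)(=O)[O-])ccc1OS(=O)(=O)[O-].[NH4+].[NH4+].[NH4+]
F7 | step 6 | barium geraldol 3,7,4'-trisulfate (three barium ions per two trianions) | COc1cc(-c2oc3cc(OS(=O)(=O)[O-])ccc3c(=O)c2OS(=O)(=O)[O-])ccc1OS(=O)(=O)[O-].COc1cc(-c2oc3cc(OS(=O)(=O)[O-])ccc3c(=O)c2OS(=O)(=O)[O-])ccc1OS(=O)(=O)[O-].[Ba+2].[Ba+2].[Ba+2]
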